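**Retrosynthetic overview** (ring A = guaiacyl ring of the C3 benzyl group, ring B = guaiacyl ring of the C4 benzyl group)
1. Target 17 ⇒ remove two ring A benzyl ethers ⇒ cut the C5–C5′ biaryl bond. The bond is made by anodic dehydrodimerisation of monomer 12, whose only free phenol sits on ring B.
2. 12 ⇒ the butyrolactone comes from acid 10 by CO2H → CH2OH and translactonisation of the dioxolanone.
3. 10 ⇒ the C3–CH2(ring A) bond comes from alkylating cis-tert-butyl-dioxolanone 8 with bromide 4.
4. 8 ⇒ the C4–CH2(ring B) bond comes from anti-alkylation of dibenzyl D-malate 2 with the same bromide 4. D-malic acid 1 supplies or controls every stereocentre.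
5. Ring order: temporary dioxolanone → butyrolactone → biaryl link between two lactones.

Assumption: the SMILES is read as the all-R (3R,4R,3′R,4′R) dimer of (+)-nortrachelogenin. Its biaryl axis carries only two ortho OH groups and rotates freely, so only the four sp3 centres need control. D-(+)-malic acid is taken as a commercial bulk chiral acid.

**Step 1**
Reactants: 1 D-(+)-malic acid [(R)-2-hydroxybutanedioic acid]
Product: 2 dibenzyl (R)-malate
Conditions: BnOH (2.2 equiv), TsOH·H2O (5 mol %), toluene, reflux, Dean–Stark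
Reagents that add atoms: benzyl alcohol, OCc1ccccc1
Why: Fischer esterification driven by azeotropic water removal leaves the bought C2 centre untouched and installs esters that one later hydrogenolysis removes together with the ring B benzyl ether.

**Step 2**
Reactants: 3 4-(benzyloxy)-3-methoxybenzyl alcohol
Product: 4 4-(benzyloxy)-3-methoxybenzyl bromide
Conditions: PBr3 (0.4 equiv), Et2O, 0 °C, 1 h; used without chromatography
Reagents that add atoms: phosphorus tribromide, BrP(Br)Br
Why: Bromide displaces the phosphite ester of an electron-rich benzylic alcohol (SN2-type PBr3 bromination), and this single bromide serves both alkylations.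

**Step 3**
Reactants: 2 dibenzyl (R)-malate; 4 4-(benzyloxy)-3-methoxybenzyl bromide
Product: 6 dibenzyl (2R,3S)-3-[4-(benzyloxy)-3-methoxybenzyl]-2-hydroxybutanedioate, via dilithium alkoxide enolate 5 (not isolated)
Conditions: LiN(SiMe3)2 (2.15 equiv), THF, −78 → −20 °C; 4 (0.95 equiv), −78 → −10 °C; 1 M HCl; chromatography
Reagents that add atoms: none
Why: Fráter–Seebach alkylation, in which the lithium-chelated alkoxide enolate 5 takes the bromide on the chelate face turned away from the C1 ester, so the bought (R)-carbinol centre sets C3 as S (anti:syn about 9:1, minor isomer removed on silica).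

**Step 4**
Reactants: 6 dibenzyl (2R,3S)-3-[4-(benzyloxy)-3-methoxybenzyl]-2-hydroxybutanedioate
Product: 7 (2R,3S)-2-hydroxy-3-(4-hydroxy-3-methoxybenzyl)butanedioic acid
Conditions: H2 (1 atm), Pd/C (10 wt %), EtOAc–EtOH, rt
Reagents that add atoms: none
Why: Catalytic hydrogenolysis cleaves both benzyl esters and the aryl benzyl ether in one neutral operation that cannot epimerise C2 or C3, so ring B is freed as a phenol before ring A is introduced.

**Step 5**
Reactants: 7 (2R,3S)-2-hydroxy-3-(4-hydroxy-3-methoxybenzyl)butanedioic acid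
Product: 8 (2S)-2-[(2R,4R)-2-tert-butyl-5-oxo-1,3-dioxolan-4-yl]-3-(4-hydroxy-3-methoxyphenyl)propanoic acid (cis-dioxolanone)
Conditions: t-BuCHO (3 equiv), TsOH·H2O (10 mol %), H2SO4 (cat.), CH2Cl2–pentane, reflux, Dean–Stark; recrystallise
Reagents that add atoms: pivalaldehyde, CC(C)(C)C=O
Why: Seebach acetalisation (self-regeneration of stereocentres) closes the α-hydroxy acid reversibly to the five-membered dioxolanone, and the thermodynamically preferred cis isomer fixes the new acetal centre (R) under control of C2 while the distal acid and the phenol stay free.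

**Step 6**
Reactants: 8 cis-dioxolanone acid; 4 4-(benzyloxy)-3-methoxybenzyl bromide
Product: 10 (2S)-2-{(2R,4R)-4-[4-(benzyloxy)-3-methoxybenzyl]-2-tert-butyl-5-oxo-1,3-dioxolan-4-yl}-3-(4-hydroxy-3-methoxyphenyl)propanoic acid, via trilithium phenolate carboxylate enolate 9 (not isolated)
Conditions: LiN(SiMe3)2 (3.3 equiv), THF, −78 °C, 45 min; 4 (1.0 equiv), −78 → −45 °C; 1 M HCl at −45 °C
Reagents that add atoms: none
Why: Seebach dioxolanone enolate alkylation, in which the enolate carbon is by far the most nucleophilic site of 9 (lithium phenolate and carboxylate ignore one equivalent of benzylic bromide in cold THF) and the bromide enters trans to the tert-butyl group, so benzyl replaces H with retention and the quaternary centre is R.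

**Step 7**
Reactants: 10 quaternary dioxolanone acid
Product: 12 (3R,4R)-3-[4-(benzyloxy)-3-methoxybenzyl]-3-hydroxy-4-(4-hydroxy-3-methoxybenzyl)oxolan-2-one (ring A O-benzyl (+)-nortrachelogenin), via hydroxymethyl dioxolanone 11 (not isolated)
Conditions: BH3·THF (3.5 equiv), THF, 0 °C → rt; H2O quench; then TsOH·H2O (20 mol %), CH2Cl2, rt
Reagents that add atoms: none
Why: Chemoselective borane reduction takes the free acid through its acyloxyborane much faster than the dioxolanone carbonyl, and the primary alcohol of 11 then attacks that carbonyl (acid-catalysed 5-exo translactonisation) and expels pivalaldehyde without touching any stereocentre.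

**Step 8**
Reactants: 12 ring A O-benzyl (+)-nortrachelogenin (two molecules)
Product: 16 5,5′-linked ring B to ring B dimer of 12 (both ring A phenols still benzylated; all four centres R), via magnesium bis(phenolate) 13 (not isolated), via bis(cyclohexadienone) dimer 14 (not isolated), via magnesium biphenolate 15 (not isolated)
Conditions: Mg(OtBu)2 (0.50 equiv), MeCN–THF 4:1 (0.1 M in 12), rt, 30 min; then undivided cell, glassy carbon anode | Pt cathode, nBu4NOTf 0.1 M, 2 mA cm−2, 1.05 F mol−1, anode kept below about +0.7 V vs Ag/AgCl, rt; 1 M HCl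
Reagents that add atoms: none
Why: Proposed new method: a redox-inert divalent magnesium ion gathers two ring B guaiacolates through O−/OMe chelation (13), which puts their oxidation roughly 0.6 V below that of the O-benzylated ring A and sets the two C5 carbons side by side, so one-electron anodic oxidation gives a bound phenoxyl radical that attacks the neighbouring bound phenolate at C5 (para position blocked, spin and charge both highest at C5, the positions needed for eight-membered ring closure onto ring A carry almost no spin), a second electron leaves at once (ECE), dienone 14 tautomerises and its two protons become H2 at the cathode to leave the seven-membered chelate 15, no stereocentre is formed or touched and no free nucleophilic base threatens the lactone; the closest known reaction types are the anodic dimerisation of vanillin phenolate to dehydrodivanillin, the borate-templated anodic ortho coupling of 2,4-dimethylphenol and the ortho-directing magnesium phenolates of the Casnati–Skattebøl formylation, none of which uses a magnesium template at an anode or a lignan lactone.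

**Step 9**
Reactants: 16 di-O-benzyl dimer
Product: 17 bis-5,5-nortrachelogenin
Conditions: H2 (1 atm), Pd/C (10 wt %), EtOAc–MeOH, rt
Reagents that add atoms: none
Why: Catalytic hydrogenolysis removes the two aryl benzyl ethers, while the lactones, the homobenzylic tertiary alcohols, the methyl ethers and the biaryl are inert and no stereocentre is affected.

**Compound list**
1 | D-(+)-malic acid, (R)-2-hydroxybutanedioic acid | OC(=O)[C@H](O)CC(=O)O | starting material
2 | dibenzyl (R)-malate | O=C(OCc1ccccc1)[C@H](O)CC(=O)OCc1ccccc1 | intermediate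
3 | 4-(benzyloxy)-3-methoxybenzyl alcohol | COc1cc(CO)ccc1OCc1ccccc1 | starting material
4 | 4-(benzyloxy)-3-methoxybenzyl bromide | COc1cc(CBr)ccc1OCc1ccccc1 | intermediate
5 | dilithium alkoxide enolate of 2 (not isolated) | [Li+].[Li+].O=C(OCc1ccccc1)[C@H]([O-])C=C([O-])OCc1ccccc1 | intermediate
6 | dibenzyl (2R,3S)-3-[4-(benzyloxy)-3-methoxybenzyl]-2-hydroxybutanedioate | O=C(OCc1ccccc1)[C@H](O)[C@H](Cc1ccc(OCc2ccccc2)c(OC)c1)C(=O)OCc1ccccc1 | intermediate
7 | (2R,3S)-2-hydroxy-3-(4-hydroxy-3-methoxybenzyl)butanedioic acid | OC(=O)[C@H](O)[C@H](Cc1ccc(O)c(OC)c1)C(=O)O | intermediate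
8 | (2S)-2-[(2R,4R)-2-tert-butyl-5-oxo-1,3-dioxolan-4-yl]-3-(4-hydroxy-3-methoxyphenyl)propanoic acid | CC(C)(C)[C@H]1OC(=O)[C@@H]([C@H](Cc2ccc(O)c(OC)c2)C(=O)O)O1 | intermediate
9 | trilithium phenolate carboxylate enolate of 8 (not isolated) | [Li+].[Li+].[Li+].CC(C)(C)[C@H]1OC([O-])=C([C@H](Cc2ccc([O-])c(OC)c2)C(=O)[O-])O1 | intermediate
10 | (2S)-2-{(2R,4R)-4-[4-(benzyloxy)-3-methoxybenzyl]-2-tert-butyl-5-oxo-1,3-dioxolan-4-yl}-3-(4-hydroxy-3-methoxyphenyl)propanoic acid | CC(C)(C)[C@H]1OC(=O)[C@@](Cc2ccc(OCc3ccccc3)c(OC)c2)([C@H](Cc2ccc(O)c(OC)c2)C(=O)O)O1 | intermediate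
11 | primary alcohol from 10 (CO2H → CH2OH, otherwise unchanged; not isolated) | CC(C)(C)[C@H]1OC(=O)[C@@](Cc2ccc(OCc3ccccc3)c(OC)c2)([C@H](Cc2ccc(O)c(OC)c2)CO)O1 | intermediate
12 | (3R,4R)-3-[4-(benzyloxy)-3-methoxybenzyl]-3-hydroxy-4-(4-hydroxy-3-methoxybenzyl)oxolan-2-one | COc1cc(C[C@]2(O)C(=O)OC[C@H]2Cc2ccc(O)c(OC)c2)ccc1OCc1ccccc1 | intermediate
13 | magnesium bis(ring B phenolate) of 12 (not isolated) | [Mg+2].COc1cc(C[C@]2(O)C(=O)OC[C@H]2Cc2ccc([O-])c(OC)c2)ccc1OCc1ccccc1.COc1cc(C[C@]2(O)C(=O)OC[C@H]2Cc2ccc([O-])c(OC)c2)ccc1OCc1ccccc1 | intermediate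
14 | C5–C5′ bis(cyclohexa-2,4-dienone) dimer (the two transient sp3 ring carbons are left undefined; not isolated) | COc1cc(C[C@]2(O)C(=O)OC[C@H]2CC2=CC(C3C=C(C[C@@H]4COC(=O)[C@@]4(O)Cc4ccc(OCc5ccccc5)c(OC)c4)C=C(OC)C3=O)C(=O)C(OC)=C2)ccc1OCc1ccccc1 | intermediate
15 | magnesium 2,2′-biphenolate of 16 (not isolated) | [Mg+2].COc1cc(C[C@]2(O)C(=O)OC[C@H]2Cc2cc(OC)c([O-])c(-c3cc(C[C@@H]4COC(=O)[C@@]4(O)Cc4ccc(OCc5ccccc5)c(OC)c4)cc(OC)c3[O-])c2)ccc1OCc1ccccc1 | intermediate
16 | 5,5′-dimer of 12, ring A phenols benzylated | COc1cc(C[C@]2(O)C(=O)OC[C@H]2Cc2cc(OC)c(O)c(-c3cc(C[C@@H]4COC(=O)[C@@]4(O)Cc4ccc(OCc5ccccc5)c(OC)c4)cc(OC)c3O)c2)ccc1OCc1ccccc1 | intermediate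
17 | bis-5,5-nortrachelogenin | COc1cc(C[C@]2(O)C(=O)OC[C@H]2Cc2cc(OC)c(O)c(-c3cc(C[C@@H]4COC(=O)[C@@]4(O)Cc4ccc(O)c(OC)c4)cc(OC)c3O)c2)ccc1O | target

**Total steps:** 9.
**Longest linear sequence:** 8 (1 → 2 → 6 → 7 → 8 → 10 → 12 → 16 → 17; the line from 3 through 4 is equally long).

**Three steps most likely to fail**

**Step 8 (new anodic coupling).**
- Risks: anode fouling by phenolic films, C–O (4-O-5) coupling, quinone methide formation at the benzylic carbon, and over-oxidation of the biphenolate.
- The fallback uses known chemistry. It sets out from 12 and comes back at 17.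
- Ring B of 12 is iodinated ortho to the free phenol (I2, NaHCO3, THF–H2O, 0 °C; phenolate-controlled aromatic substitution as for 5-iodovanillin) to the 5-iodophenol F1.
- The phenol is capped (BnBr, K2CO3, acetone, reflux) to the iodo bis(benzyl ether) F2.
- Two molecules are joined by nickel-catalysed reductive homocoupling (NiCl2(PPh3)2 10 mol %, Zn, Et4NI, THF, 50 °C; zerovalent nickel is formed in situ) to the tetra-O-benzyl dimer F3.
- All four benzyl ethers are hydrogenolysed under the conditions of step 9 to give 17.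

**Step 6 (alkylation of a trianion carrying a free phenolate).**
- Risks: poor solubility of 9, O-benzylation of the phenolate, and enolate decay on warming.
- The fallback masks the phenol, so the alkylation runs on the well-behaved carboxylate–enolate dianion. It sets out from 8 and comes back at 12.
- 8 is silylated (TBSCl 2.3 equiv, imidazole, DMF) to the silyl ether silyl ester F4, and mild hydrolysis (AcOH–THF–H2O) gives the aryl silyl ether acid F5.
- Alkylation (LiN(SiMe3)2 2.2 equiv, 4, THF, −78 °C) gives the quaternary silyl ether acid F6.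
- BH3·THF gives the silyl ether hydroxymethyl dioxolanone F7, and TsOH in CH2Cl2 closes it to the ring B silyl ether lactone F8.
- nBu4NF/AcOH in THF at 0 °C frees the phenol to give 12.

**Step 7 (borane reduction of an acid flanked by a quaternary carbon).**
- Risks: slow reduction and competing attack on the dioxolanone.
- The fallback reverses the order of reduction and alkylation and relies on substrate control. It sets out from 8, bypasses 10 and 11, and comes back at 12.
- The much less hindered acid of 8 is reduced (BH3·THF) to the unalkylated hydroxymethyl dioxolanone F9.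
- TsOH closes it to the cis α-hydroxy-β-benzyl lactone F10.
- The trilithium salt of this lactone (LiN(SiMe3)2 3.2 equiv, THF, −78 °C) is alkylated with 4. The bromide enters anti to the C4 benzyl group, the known way to trans-dibenzyl α-hydroxy lactone lignans, and gives 12.

**Further compounds**
F1 | step 8 | (3R,4R)-3-[4-(benzyloxy)-3-methoxybenzyl]-3-hydroxy-4-(4-hydroxy-3-iodo-5-methoxybenzyl)oxolan-2-one | COc1cc(C[C@]2(O)C(=O)OC[C@H]2Cc2cc(I)c(O)c(OC)c2)ccc1OCc1ccccc1
F2 | step 8 | (3R,4R)-3-[4-(benzyloxy)-3-methoxybenzyl]-4-[4-(benzyloxy)-3-iodo-5-methoxybenzyl]-3-hydroxyoxolan-2-one | COc1cc(C[C@]2(O)C(=O)OC[C@H]2Cc2cc(I)c(OCc3ccccc3)c(OC)c2)ccc1OCc1ccccc1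
F3 | step 8 | tetra-O-benzyl bis-5,5-nortrachelogenin | COc1cc(C[C@]2(O)C(=O)OC[C@H]2Cc2cc(OC)c(OCc3ccccc3)c(-c3cc(C[C@@H]4COC(=O)[C@@]4(O)Cc4ccc(OCc5ccccc5)c(OC)c4)cc(OC)c3OCc3ccccc3)c2)ccc1OCc1ccccc1
F4 | step 6 | aryl TBS ether TBS ester of 8 | CC(C)(C)[C@H]1OC(=O)[C@@H]([C@H](Cc2ccc(O[Si](C)(C)C(C)(C)C)c(OC)c2)C(=O)O[Si](C)(C)C(C)(C)C)O1
F5 | step 6 | aryl TBS ether of 8 (free acid) | CC(C)(C)[C@H]1OC(=O)[C@@H]([C@H](Cc2ccc(O[Si](C)(C)C(C)(C)C)c(OC)c2)C(=O)O)O1
F6 | step 6 | aryl TBS ether of 10 | CC(C)(C)[C@H]1OC(=O)[C@@](Cc2ccc(OCc3ccccc3)c(OC)c2)([C@H](Cc2ccc(O[Si](C)(C)C(C)(C)C)c(OC)c2)C(=O)O)O1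
F7 | step 6 | aryl TBS ether of 11 | CC(C)(C)[C@H]1OC(=O)[C@@](Cc2ccc(OCc3ccccc3)c(OC)c2)([C@H](Cc2ccc(O[Si](C)(C)C(C)(C)C)c(OC)c2)CO)O1
F8 | step 6 | ring B TBS ether of 12 | COc1cc(C[C@]2(O)C(=O)OC[C@H]2Cc2ccc(O[Si](C)(C)C(C)(C)C)c(OC)c2)ccc1OCc1ccccc1
F9 | step 7 | primary alcohol from 8 (CO2H → CH2OH) | CC(C)(C)[C@H]1OC(=O)[C@@H]([C@H](Cc2ccc(O)c(OC)c2)CO)O1
F10 | step 7 | (3R,4R)-3-hydroxy-4-(4-hydroxy-3-methoxybenzyl)oxolan-2-one | O[C@H]1C(=O)OC[C@H]1Cc1ccc(O)c(OC)c1
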